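**Plan**

- Retrosynthesis (flavan numbering throughout): remove the two phenol protecting groups; trace the C4–OH bond back to the C3=C4 alkene of a (2S)-flav-3-ene; open ring C at C4–C4a to an (S)-aryl propargyl ether; cut O1–C2 into a prenylated phenol and a racemic propargylic carbonate; cut C8–CH2 (prenyl) and C2–C3 (ethynyl).
- Forward: ring A is bought as 5-methoxyresorcinol and dressed (O5 silyl ether, C8 prenyl by directed lithiation); ring B comes from 4-hydroxybenzaldehyde; the halves are joined through O1–C2; ring C closes last through C4–C4a.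
- Enabling feature: in ring A, C4a is the only unsubstituted carbon ortho to O1 (the other ortho carbon, C8, carries the prenyl group), and it is ortho to O1 and O5 and para to O7. An alkyne tethered through O1–C2 can therefore be arylated only there, in a 6-endo sense.
- Stereochemistry: C2 (S) is set by a copper/pybox propargylic etherification and no bond to it is broken afterwards. C4 (R, 2,4-trans) is relayed from C2 by syn Cu–H addition to C3=C4 on the face opposite the C2 aryl, then C–B oxidation with retention.

Key step: step 8

Assumption: the sense of induction of the pybox ligand in step 7 is adjustable by choice of ligand antipode; the antipode that delivers the (S)-ether is meant throughout.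

"Prenyl" = 3-methylbut-2-en-1-yl; TIPS = triisopropylsilyl; Piv = pivaloyl.

**Step 1**
Reactants: 1 5-methoxyresorcinol
Product: 2 3-methoxy-5-(triisopropylsilyloxy)phenol
Conditions: TIPSCl (1.0 equiv), imidazole, DMF, 0 °C → rt
Reagents that add atoms: triisopropylsilyl chloride, CC(C)[Si](Cl)(C(C)C)C(C)C
Why: Mono-silylation of a symmetrical diphenol (silyl ether formation) has no regiochemical issue because both hydroxyls are equivalent, and the bis-ether and unreacted 1 are separable and recyclable.

**Step 2**
Reactants: 2 3-methoxy-5-(triisopropylsilyloxy)phenol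
Product: 3 1-methoxy-3-(methoxymethoxy)-5-(triisopropylsilyloxy)benzene
Conditions: MOMCl, i-Pr2NEt, CH2Cl2, 0 °C → rt
Reagents that add atoms: chloromethyl methyl ether, COCCl
Why: O-Alkylation of the free phenol with MOMCl under amine base installs a strong ortho-directing group without disturbing the aryl TIPS ether.

**Step 3**
Reactants: 3 1-methoxy-3-(methoxymethoxy)-5-(triisopropylsilyloxy)benzene; 4 prenyl bromide
Product: 6 1-methoxy-3-(methoxymethoxy)-2-prenyl-5-(triisopropylsilyloxy)benzene, via C2 aryllithium 5 (not isolated)
Conditions: n-BuLi, THF, 0 °C; then CuI (10 mol %), prenyl bromide, −78 °C → rt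
Reagents that add atoms: n-butyllithium, [Li]CCCC (provides the lithium of 5; none of its atoms remains in 6)
Why: Directed ortho-metalation removes the proton flanked by OMOM and OMe, the only site chelated by two donors, while both positions next to the bulky, non-coordinating OTIPS are shielded; the aryllithium is then allylated at the primary carbon of prenyl bromide under copper catalysis.

**Step 4**
Reactants: 6 1-methoxy-3-(methoxymethoxy)-2-prenyl-5-(triisopropylsilyloxy)benzene
Product: 7 3-methoxy-2-prenyl-5-(triisopropylsilyloxy)phenol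
Conditions: conc. HCl (cat.), MeOH, rt
Reagents that add atoms: none
Why: Acid-catalysed acetal exchange cleaves the aryl MOM ether much faster than dilute acid at room temperature protonates the trisubstituted olefin or solvolyses an aryl TIPS ether.

**Step 5**
Reactants: 8 4-hydroxybenzaldehyde
Product: 9 4-formylphenyl pivalate
Conditions: PivCl, Et3N, DMAP (cat.), CH2Cl2, 0 °C → rt
Reagents that add atoms: pivaloyl chloride, CC(C)(C)C(=O)Cl
Why: O-Acylation of the phenol gives a hindered, electron-withdrawing ester that later damps ionisation at the benzylic C2 and survives Grignard, copper and gold chemistry.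

**Step 6**
Reactants: 9 4-formylphenyl pivalate; 10 ethynylmagnesium bromide
Product: 12 tert-butyl 1-[4-(pivaloyloxy)phenyl]prop-2-yn-1-yl carbonate (racemic), via bromomagnesium propargylic alkoxide 11 (not isolated)
Conditions: HC≡CMgBr, THF, −78 → 0 °C; then Boc2O, 0 °C → rt
Reagents that add atoms: di-tert-butyl dicarbonate, CC(C)(C)OC(=O)OC(=O)OC(C)(C)C
Why: Grignard 1,2-addition to the aldehyde is far faster than attack on the hindered aryl pivalate at low temperature, and the magnesium alkoxide is trapped in the same flask by Boc2O; the product is racemic by design because the next step is enantioconvergent.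

**Step 7**
Reactants: 7 3-methoxy-2-prenyl-5-(triisopropylsilyloxy)phenol; 12 tert-butyl 1-[4-(pivaloyloxy)phenyl]prop-2-yn-1-yl carbonate (racemic)
Product: 13 (S)-4-{1-[3-methoxy-2-prenyl-5-(triisopropylsilyloxy)phenoxy]prop-2-yn-1-yl}phenyl pivalate
Conditions: CuOTf·½C6H6 (5 mol %), Ph-pybox (10 mol %, antipode giving the S ether), i-Pr2NEt, THF, −20 °C
Reagents that add atoms: none
Why: Copper-catalysed asymmetric propargylic etherification: the copper acetylide of 12 loses tert-butyl carbonate to give a copper allenylidene, and the phenoxide of 7 attacks its γ-carbon inside the pybox pocket, which sets C2 as S from either enantiomer of 12; the TIPS ether flanks both free ring carbons of 7 and so discourages C-propargylation.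

**Step 8**
Reactants: 13 (S)-4-{1-[3-methoxy-2-prenyl-5-(triisopropylsilyloxy)phenoxy]prop-2-yn-1-yl}phenyl pivalate
Product: 14 4-[(2S)-7-methoxy-8-prenyl-5-(triisopropylsilyloxy)-2H-chromen-2-yl]phenyl pivalate
Conditions: [JohnPhosAu(MeCN)]SbF6 (2 mol %), CH2Cl2, 0 °C → rt
Reagents that add atoms: none
Why: The cationic gold(I) centre binds the terminal alkyne, and C4a of ring A attacks the terminal alkyne carbon anti to gold in a Friedel–Crafts sense; loss of the ring proton and protodeauration of the C3 vinylgold then release the C3=C4 alkene. The closest known reaction type is the gold(I)-catalysed intramolecular hydroarylation of aryl propargyl ethers to 2H-chromenes. Ring C closes in the 6-endo-dig mode through the new C4–C4a bond. No stereocentre is created and none of the bonds at C2 is broken, so the S configuration from step 7 is carried over unchanged. The step needs arylation at C4a to outrun 5-exo closure, ionisation of C2–O1 and attack by the prenyl olefin: C8 is blocked, so C4a is the only ortho carbon available, and its three oxygen donors (O1 and O5 ortho, O7 para) make it far more nucleophilic than the remote trisubstituted alkene, which could only close a seven-membered or larger ring. The electron-poor 4'-pivalate and a non-oxophilic catalyst at or below room temperature disfavour C2 ionisation.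

**Step 9**
Reactants: 14 4-[(2S)-7-methoxy-8-prenyl-5-(triisopropylsilyloxy)-2H-chromen-2-yl]phenyl pivalate
Product: 16 4-[(2S,4R)-4-hydroxy-7-methoxy-8-prenyl-5-(triisopropylsilyloxy)chroman-2-yl]phenyl pivalate, via C4 pinacolboronate 15 (not isolated)
Conditions: CuCl (5 mol %), dppbz (5 mol %), NaOt-Bu (10 mol %), HBpin, toluene, rt; then NaBO3·4H2O, THF/H2O, 0 °C → rt
Reagents that add atoms: pinacolborane, CC1(C)OBOC1(C)C (boryl group of 15; only the C3 hydrogen remains in 16); sodium perborate tetrahydrate, [Na+].[O-]OB=O (oxygen at C4)
Why: Copper hydride-catalysed Markovnikov hydroboration of a cyclic vinylarene: L2Cu–H adds syn to C3=C4 with copper at the benzylic C4 on the face opposite the C2 aryl (axial at C4, away from the peri O5 substituent), σ-bond metathesis with HBpin and perborate oxidation both retain configuration, so C4 becomes R (2,4-trans), while the isolated prenyl olefin and the pivalate do not react with Cu–H at room temperature.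

**Step 10**
Reactants: 16 4-[(2S,4R)-4-hydroxy-7-methoxy-8-prenyl-5-(triisopropylsilyloxy)chroman-2-yl]phenyl pivalate
Product: 18 (2S,4R)-2-(4-hydroxyphenyl)-7-methoxy-8-prenylchromane-4,5-diol (target), via 5-O-TIPS 4,4'-diol 17 (not isolated)
Conditions: K2CO3 (0.3 equiv), MeOH, rt; then AcOH, TBAF, THF, 0 °C; pH 7 work-up
Reagents that add atoms: none
Why: Base-catalysed methanolysis of the aryl pivalate followed by buffered fluoride cleavage of the aryl silyl ether unmasks both phenols without acid, which would ionise the electron-rich benzylic C4–OH, and without touching C2, C4 or the prenyl group.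

**Compound list**

1 | 5-methoxyresorcinol | COc1cc(O)cc(O)c1 | starting material
2 | 3-methoxy-5-(triisopropylsilyloxy)phenol | COc1cc(O)cc(O[Si](C(C)C)(C(C)C)C(C)C)c1 | intermediate
3 | 1-methoxy-3-(methoxymethoxy)-5-(triisopropylsilyloxy)benzene | COCOc1cc(OC)cc(O[Si](C(C)C)(C(C)C)C(C)C)c1 | intermediate
4 | prenyl bromide (1-bromo-3-methylbut-2-ene) | CC(C)=CCBr | starting material
5 | 2-methoxy-6-(methoxymethoxy)-4-(triisopropylsilyloxy)phenyllithium (not isolated) | COCOc1cc(O[Si](C(C)C)(C(C)C)C(C)C)cc(OC)c1[Li] | intermediate
6 | 1-methoxy-3-(methoxymethoxy)-2-prenyl-5-(triisopropylsilyloxy)benzene | COCOc1cc(O[Si](C(C)C)(C(C)C)C(C)C)cc(OC)c1CC=C(C)C | intermediate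
7 | 3-methoxy-2-prenyl-5-(triisopropylsilyloxy)phenol | COc1cc(O[Si](C(C)C)(C(C)C)C(C)C)cc(O)c1CC=C(C)C | intermediate
8 | 4-hydroxybenzaldehyde | O=Cc1ccc(O)cc1 | starting material
9 | 4-formylphenyl pivalate | CC(C)(C)C(=O)Oc1ccc(C=O)cc1 | intermediate
10 | ethynylmagnesium bromide | C#C[Mg]Br | starting material
11 | bromomagnesium 1-[4-(pivaloyloxy)phenyl]prop-2-yn-1-olate, racemic (not isolated) | C#CC(O[Mg]Br)c1ccc(OC(=O)C(C)(C)C)cc1 | intermediate
12 | tert-butyl 1-[4-(pivaloyloxy)phenyl]prop-2-yn-1-yl carbonate, racemic | C#CC(OC(=O)OC(C)(C)C)c1ccc(OC(=O)C(C)(C)C)cc1 | intermediate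
13 | (S)-4-{1-[3-methoxy-2-prenyl-5-(triisopropylsilyloxy)phenoxy]prop-2-yn-1-yl}phenyl pivalate | C#C[C@H](Oc1cc(O[Si](C(C)C)(C(C)C)C(C)C)cc(OC)c1CC=C(C)C)c1ccc(OC(=O)C(C)(C)C)cc1 | intermediate
14 | 4-[(2S)-7-methoxy-8-prenyl-5-(triisopropylsilyloxy)-2H-chromen-2-yl]phenyl pivalate | COc1cc(O[Si](C(C)C)(C(C)C)C(C)C)c2C=C[C@@H](c3ccc(OC(=O)C(C)(C)C)cc3)Oc2c1CC=C(C)C | intermediate
15 | 4-[(2S,4R)-7-methoxy-8-prenyl-4-(4,4,5,5-tetramethyl-1,3,2-dioxaborolan-2-yl)-5-(triisopropylsilyloxy)chroman-2-yl]phenyl pivalate (not isolated) | COc1cc(O[Si](C(C)C)(C(C)C)C(C)C)c2c(c1CC=C(C)C)O[C@H](c1ccc(OC(=O)C(C)(C)C)cc1)C[C@H]2B1OC(C)(C)C(C)(C)O1 | intermediate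
16 | 4-[(2S,4R)-4-hydroxy-7-methoxy-8-prenyl-5-(triisopropylsilyloxy)chroman-2-yl]phenyl pivalate | COc1cc(O[Si](C(C)C)(C(C)C)C(C)C)c2c(c1CC=C(C)C)O[C@H](c1ccc(OC(=O)C(C)(C)C)cc1)C[C@H]2O | intermediate
17 | (2S,4R)-2-(4-hydroxyphenyl)-7-methoxy-8-prenyl-5-(triisopropylsilyloxy)chroman-4-ol (not isolated) | COc1cc(O[Si](C(C)C)(C(C)C)C(C)C)c2c(c1CC=C(C)C)O[C@H](c1ccc(O)cc1)C[C@H]2O | intermediate
18 | (2S,4R)-2-(4-hydroxyphenyl)-7-methoxy-8-prenylchromane-4,5-diol (4,5,4'-trihydroxy-7-methoxy-8-prenylflavan) | COc1cc(O)c2c(c1CC=C(C)C)O[C@H](c1ccc(O)cc1)C[C@H]2O | target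

**Step count and risks**

Total: 10 steps. Longest linear sequence: 8 steps (steps 1–4 and 7–10); the carbonate branch (steps 5–6) joins at step 7.

Most likely to fail:

Step 9. Hydrocupration at C4 may be slow, since C4 is crowded by the peri O5 silyl ether and sits on a very electron-rich ring. That would cost regio- or facial control; copper at C3 would be followed by β-aryloxide elimination and opening of ring C. The fallback leaves the copper hydride cycle for rhodium(I)-catalysed hydroboration with catecholborane ([Rh(cod)2]BF4 with a chelating phosphine or the matched antipode of a P,N ligand such as QUINAP, THF, rt). This runs through B–H oxidative addition, insertion to an η3-benzylrhodium and C–B reductive elimination, and it has precedent for placing boron at C4 of 2H-chromenes. It sets out from 14 and passes the (2S,4R) C4 catecholboronate 4-[(2S,4R)-4-(1,3,2-benzodioxaborol-2-yl)-7-methoxy-8-prenyl-5-(triisopropylsilyloxy)chroman-2-yl]phenyl pivalate F1. F1 is oxidised in the same flask with sodium perborate, and the fallback comes back to the route at 16.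

Step 7. The ambident phenoxide of the very electron-rich 7 may attack the copper allenylidene through a ring carbon instead of oxygen, or the ortho-prenyl group may lower the enantioselectivity. The fallback moves the stereochemistry into the propargylic alcohol and forms O1–C2 by Mitsunobu inversion. It sets out from 9: zinc alkynylation with trimethylsilylacetylene (Me2Zn, ProPhenol ligand, toluene) should give (S)-4-[1-hydroxy-3-(trimethylsilyl)prop-2-yn-1-yl]phenyl pivalate F2. Its descriptor is S only because silylethynyl outranks aryl; the spatial arrangement is that of the next compound. C-Desilylation (TBAF/AcOH, THF, −20 °C) gives (R)-4-(1-hydroxyprop-2-yn-1-yl)phenyl pivalate F3. Coupling of F3 with phenol 7 (PPh3, DIAD, toluene, 0 °C) proceeds with inversion and comes back to the route at 13.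

Step 3. Metalation may partly occur next to the silyl ether and trigger O→C silyl migration, or the doubly ortho-substituted aryllithium may be allylated sluggishly or at the tertiary terminus. The fallback drops the MOM/lithiation sequence for direct ortho C-alkylation of a phenoxide. It sets out from 2: the sodium salt (NaH, toluene, 0 °C) is treated with prenyl bromide 4 at rt. The contact ion pair alkylates at carbon ortho to oxygen, and the only ortho carbon not screened by the TIPS ether is the one between OH and OMe. The fallback comes back to the route at 7 and bypasses 3, 5 and 6.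

**Further compounds**

F1 | step 9 | 4-[(2S,4R)-4-(1,3,2-benzodioxaborol-2-yl)-7-methoxy-8-prenyl-5-(triisopropylsilyloxy)chroman-2-yl]phenyl pivalate | COc1cc(O[Si](C(C)C)(C(C)C)C(C)C)c2c(c1CC=C(C)C)O[C@H](c1ccc(OC(=O)C(C)(C)C)cc1)C[C@H]2B1Oc2ccccc2O1
F2 | step 7 | (S)-4-[1-hydroxy-3-(trimethylsilyl)prop-2-yn-1-yl]phenyl pivalate | C[Si](C)(C)C#C[C@@H](O)c1ccc(OC(=O)C(C)(C)C)cc1
F3 | step 7 | (R)-4-(1-hydroxyprop-2-yn-1-yl)phenyl pivalate | C#C[C@@H](O)c1ccc(OC(=O)C(C)(C)C)cc1
F0 | step 3 | none | none
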